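A direct plan would take both benzene rings from commercial arenes and join them late through the aryl–oxygen bond. The resorcinol ring would be dibenzylated, formylated and oxidised to 2,4-bis(benzyloxy)-6-pentylbenzoic acid (A1). Ring B would be made as the salicylate methyl 2-hydroxy-4-methoxy-6-pentanoylbenzoate (A2). A copper-mediated decarboxylative C–O coupling of A1 with A2 would give the dibenzyl ether A3 of the target, and hydrogenolysis would end the route. No stereocentre or ring closure would be at stake; the weak steps would be:
(a) the C–O coupling, which would have to make an ether with three ortho substituents from a chelated, weakly nucleophilic phenol and a doubly ortho-substituted aryl radical. Such a union has no precedent for phenol partners, would need excess copper salt on both finished fragments, and could escape by protodecarboxylation or aryl ester formation;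
(b) benzylation, formylation and oxidation, three steps on ring A that install a carboxyl carbon only for the coupling to throw it away;
(c) the closing cleavage of two benzyl ethers over palladium, run on the most valuable material beside an aryl ketone that can be reduced under the same conditions.

**Plan of the new route**
The retrosynthesis cuts ring A itself, at C1–C6 and C2–C3 (C1 = ether carbon, C2 and C4 = hydroxyl carbons, C6 = pentyl carbon). The O–C1 bond is cut only at a stage where C1 is the sp3 carbon of a chloromalonate.
This is possible because ring A is a 5-pentylresorcinol whose ether oxygen sits on C1, next to the C2 hydroxyl. O–C1–C2(OH) is thus the O–CH–CO2Me unit of an aryloxymalonate, and C3–C6 with the pentyl chain are C1–C4 of non-3-en-2-one, the pairing of the classical malonate–enone resorcinol synthesis.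
Ring B arises first from 3,5-dimethoxybenzonitrile (steps 1–4). Ring A is grown last on the ring B phenol oxygen: SN2 etherification (step 5), Michael–Claisen annulation (step 6), aromatisation with loss of the spare ester as dimethyl carbonate (step 7).
The hindered aryl ether coupling becomes an SN2 reaction at carbon. Ring A needs no protecting group, formylation or oxidation to an acid, because its hydroxyls are born as the dione carbonyls. Nothing is hydrogenated beside the ketone.

Key step: step 6

Remark on the chemistry: the target has no stereocentre. The stereocentres of 11–14 are uncontrolled and are erased in step 7, so these compounds are carried as racemic mixtures (12 as a mixture of diastereomers, drawn as one enol tautomer).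

Step 1
Reactants: 1 3,5-dimethoxybenzonitrile
Product: 3 1-(3,5-dimethoxyphenyl)pentan-1-one, via bromomagnesium ketiminate 2 (not isolated)
Conditions: n-BuMgBr (1.5 equiv), THF, 0 → 65 °C; then 2 M HCl, rt
Reagents that add atoms: n-butylmagnesium bromide, CCCC[Mg]Br; water, O
Why: Grignard addition to a nitrile stops at the N-magnesio ketimine 2, which aqueous acid hydrolyses to the ketone, so no tertiary alcohol can form.

Step 2
Reactants: 3 1-(3,5-dimethoxyphenyl)pentan-1-one
Product: 4 1-(2-bromo-3,5-dimethoxyphenyl)pentan-1-one
Conditions: NBS (1.05 equiv), MeCN, 0 °C → rt, dark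
Reagents that add atoms: N-bromosuccinimide, O=C1CCC(=O)N1Br
Why: Electrophilic aromatic bromination; 3,5-dimethoxyaryl carbonyl compounds are brominated para to one methoxy group and ortho to the acyl group rather than between the two methoxy groups, and the polar, acid-free medium disfavours α-bromination of the ketone.

Step 3
Reactants: 4 1-(2-bromo-3,5-dimethoxyphenyl)pentan-1-one
Product: 5 methyl 2,4-dimethoxy-6-pentanoylbenzoate
Conditions: Pd(OAc)2 (5 mol %), Xantphos (7.5 mol %), CO (5 bar), Et3N, MeOH/DMF (1:2), 90 °C
Reagents that add atoms: carbon monoxide, [C-]#[O+]; methanol, CO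
Why: Palladium-catalysed alkoxycarbonylation of an aryl bromide (Heck carbonylation); oxidative addition to zerovalent palladium, CO insertion and methanolysis of the acylpalladium give the methyl ester, the wide bite angle of Xantphos supporting the hindered ortho-acyl bromide.

Step 4
Reactants: 5 methyl 2,4-dimethoxy-6-pentanoylbenzoate
Product: 7 methyl 2-hydroxy-4-methoxy-6-pentanoylbenzoate, via dichloroboryl ether 6 (not isolated)
Conditions: BCl3 (1.2 equiv), CH2Cl2, −78 → 0 °C; then H2O
Reagents that add atoms: none
Why: Chelation-controlled Lewis acid demethylation; BCl3 bound to the ester carbonyl cleaves only the methoxy group ortho to it through a six-membered chelate, so the para methoxy group and the methyl ester survive.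

Step 5
Reactants: 7 methyl 2-hydroxy-4-methoxy-6-pentanoylbenzoate; 8 dimethyl 2-chloropropanedioate
Product: 9 dimethyl 2-[5-methoxy-2-(methoxycarbonyl)-3-pentanoylphenoxy]propanedioate
Conditions: 8 (1.3 equiv), K2CO3 (1.5 equiv), acetone, 50 °C
Reagents that add atoms: none
Why: Williamson ether synthesis at an activated secondary chloride (the standard preparation of 2-aryloxymalonates); the salicylate phenoxide displaces chloride by SN2, so the future diaryl ether C–O bond is made at an sp3 carbon before ring A exists, and mild carbonate at moderate temperature keeps the acidic product from cyclising onto the neighbouring ester.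

Step 6
Reactants: 9 dimethyl 2-[5-methoxy-2-(methoxycarbonyl)-3-pentanoylphenoxy]propanedioate; 10 (E)-non-3-en-2-one
Product: 12 methyl 2-hydroxy-1-[5-methoxy-2-(methoxycarbonyl)-3-pentanoylphenoxy]-4-oxo-6-pentylcyclohex-2-ene-1-carboxylate (enol form of the 2,4-dione; racemic diastereomer mixture), via Michael adduct 11 (not isolated)
Conditions: 10 (1.5 equiv), NaOMe (1.3 equiv), MeOH, 0 → 55 °C; then AcOH
Reagents that add atoms: none
Why: Michael–Claisen annulation, the reaction type by which dimedone and the cyclohexanedione precursor of olivetol are made from malonates and enones: methoxide deprotonates only the malonate C–H of 9 (far more acidic than the ketone α-hydrogens), the carbanion adds to C4 of 10 to give 11 (bond C1–C6 of ring A), and the methyl ketone enolate of 11 then acylates on one malonate ester (bond C2–C3). Ring A closes in the 6-(enolendo)-exo-trig mode, and since only the methyl group can close a six-membered ring, the pentyl chain must end next to the aryloxy carbon. The closure is pulled forward by formation of the stabilised enolate of the cyclic 1,3-dione, which also protects 12 from retro-Claisen cleavage. The two new stereocentres (C1 and C6 of the cyclohexene) are not controlled and need not be, since both become sp2 carbons in step 7. The selectivity needed is addition and closure on the aliphatic malonate ester rather than on ring B: attack of the malonate anion on the adjacent benzoate cannot give an enolisable product and so lacks a driving force, and the benzoate, flanked on both sides and conjugated with two ring oxygens, is a much poorer acylating agent towards any ketone enolate than the α-aryloxy malonate ester.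

Step 7
Reactants: 12 methyl 2-hydroxy-1-[5-methoxy-2-(methoxycarbonyl)-3-pentanoylphenoxy]-4-oxo-6-pentylcyclohex-2-ene-1-carboxylate
Product: 15 methyl 2-(2,4-dihydroxy-6-pentylphenoxy)-4-methoxy-6-pentanoylbenzoate (target), via bromodione 13 (not isolated), via dienone ester 14 (not isolated)
Conditions: Br2 (1.0 equiv), DMF, 0 °C then 80 °C; then K2CO3 (4 equiv), MeOH, rt; then 1 M HCl
Reagents that add atoms: none
Why: Bromination–dehydrobromination aromatisation of a dihydroresorcinol as used for olivetol (enol bromination, bromine shift to the α′ carbon under HBr, loss of HBr on warming) gives dienone 14, whose quaternary C1 keeps ring A non-aromatic and inert to bromine until carbonate in methanol is added; methoxide then attacks the ester on the quaternary carbon (retro-Claisen cleavage) and expels ring A as its aromatic resorcinolate with dimethyl carbonate as the other fragment, which erases both stereocentres of 12.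

**Compound list**
1 | 3,5-dimethoxybenzonitrile | COc1cc(OC)cc(C#N)c1 | starting material
2 | bromomagnesium salt of 1-(3,5-dimethoxyphenyl)pentan-1-imine (not isolated) | CCCCC(=N[Mg]Br)c1cc(OC)cc(OC)c1 | intermediate
3 | 1-(3,5-dimethoxyphenyl)pentan-1-one | CCCCC(=O)c1cc(OC)cc(OC)c1 | intermediate
4 | 1-(2-bromo-3,5-dimethoxyphenyl)pentan-1-one | CCCCC(=O)c1cc(OC)cc(OC)c1Br | intermediate
5 | methyl 2,4-dimethoxy-6-pentanoylbenzoate | CCCCC(=O)c1cc(OC)cc(OC)c1C(=O)OC | intermediate
6 | methyl 2-(dichloroboryloxy)-4-methoxy-6-pentanoylbenzoate (not isolated) | CCCCC(=O)c1cc(OC)cc(OB(Cl)Cl)c1C(=O)OC | intermediate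
7 | methyl 2-hydroxy-4-methoxy-6-pentanoylbenzoate | CCCCC(=O)c1cc(OC)cc(O)c1C(=O)OC | intermediate
8 | dimethyl 2-chloropropanedioate (dimethyl chloromalonate) | COC(=O)C(Cl)C(=O)OC | starting material
9 | dimethyl 2-[5-methoxy-2-(methoxycarbonyl)-3-pentanoylphenoxy]propanedioate | CCCCC(=O)c1cc(OC)cc(OC(C(=O)OC)C(=O)OC)c1C(=O)OC | intermediate
10 | (E)-non-3-en-2-one | CCCCC/C=C/C(C)=O | starting material
11 | dimethyl 2-[5-methoxy-2-(methoxycarbonyl)-3-pentanoylphenoxy]-2-(2-oxononan-4-yl)propanedioate, racemic (not isolated) | CCCCCC(CC(C)=O)C(Oc1cc(OC)cc(C(=O)CCCC)c1C(=O)OC)(C(=O)OC)C(=O)OC | intermediate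
12 | methyl 2-hydroxy-1-[5-methoxy-2-(methoxycarbonyl)-3-pentanoylphenoxy]-4-oxo-6-pentylcyclohex-2-ene-1-carboxylate, racemic mixture of diastereomers | CCCCCC1CC(=O)C=C(O)C1(Oc1cc(OC)cc(C(=O)CCCC)c1C(=O)OC)C(=O)OC | intermediate
13 | methyl 3-bromo-1-[5-methoxy-2-(methoxycarbonyl)-3-pentanoylphenoxy]-2,4-dioxo-6-pentylcyclohexane-1-carboxylate, mixture of stereoisomers (not isolated) | CCCCCC1CC(=O)C(Br)C(=O)C1(Oc1cc(OC)cc(C(=O)CCCC)c1C(=O)OC)C(=O)OC | intermediate
14 | methyl 4-hydroxy-1-[5-methoxy-2-(methoxycarbonyl)-3-pentanoylphenoxy]-2-oxo-6-pentylcyclohexa-3,5-diene-1-carboxylate, racemic (not isolated) | CCCCCC1=CC(O)=CC(=O)C1(Oc1cc(OC)cc(C(=O)CCCC)c1C(=O)OC)C(=O)OC | intermediate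
15 | methyl 2-(2,4-dihydroxy-6-pentylphenoxy)-4-methoxy-6-pentanoylbenzoate | CCCCCc1cc(O)cc(O)c1Oc1cc(OC)cc(C(=O)CCCC)c1C(=O)OC | target

Total steps: 7. Longest linear sequence: 7 steps (1 → 15); 8 and 10 are commercial and enter directly.

**Steps most likely to fail**

Step 6. Dieckmann-type closure of the malonate carbanion of 9 onto the neighbouring benzoate with loss of dimethyl carbonate, or reversal of the hindered conjugate addition, may outrun the Claisen closure. The fallback sets out from 9 and returns at 15; it makes that closure deliberate and uses the ring B carboxyl carbon as a relay.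
- Heating 9 with K2CO3 in DMF at 90 °C should give methyl 3-hydroxy-6-methoxy-4-pentanoyl-1-benzofuran-2-carboxylate F1.
- The keto tautomer of F1 is a cyclic β-keto ester of a class known to add to enones at C2. With 10 and catalytic DBU in MeCN it should give methyl 6-methoxy-3-oxo-2-(2-oxononan-4-yl)-4-pentanoyl-2,3-dihydro-1-benzofuran-2-carboxylate F2.
- NaOMe in MeOH should open the non-enolisable β-keto ester of F2 by retro-Claisen attack on the ring ketone, which restores the methyl ester of ring B. The methyl ketone then closes on the remaining aliphatic ester to give methyl 2-[(2-hydroxy-4-oxo-6-pentylcyclohex-2-en-1-yl)oxy]-4-methoxy-6-pentanoylbenzoate F3.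
- F3 still carries a hydrogen on the ether carbon, so Br2 in DMF (0 °C, then 80 °C) should aromatise it directly to 15.

Step 7. Bromine may be transferred to the ketone α-carbon or to an aromatic ring, or the shift and elimination of bromine may stay incomplete. The fallback sets out from 12 and returns at 15 through 14 without any halogen: Pd(O2CCF3)2 (5 mol %), 2-(dimethylamino)pyridine, TsOH, O2 (1 atm), DMSO, 80 °C. This is the palladium-catalysed aerobic dehydrogenation used to turn cyclohexenones into phenols. The quaternary carbon allows unsaturation only between C5 and C6, so 14 should result, and K2CO3 in MeOH then gives 15 as in step 7.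

Step 5. Chlorine may be transferred from 8 to the electron-rich phenoxide, or the acidic product may cyclise onto the ring B ester under carbonate. The fallback sets out from 7 and returns at 9 without base: dimethyl diazomalonate, Rh2(OAc)4 (1 mol %), 1,2-dichloroethane, 80 °C. Rhodium carbenoid insertion into phenol O–H bonds is an established neutral route to aryloxymalonates.

**Further compounds**
F1 | step 6 | methyl 3-hydroxy-6-methoxy-4-pentanoyl-1-benzofuran-2-carboxylate | CCCCC(=O)c1cc(OC)cc2oc(C(=O)OC)c(O)c12
F2 | step 6 | methyl 6-methoxy-3-oxo-2-(2-oxononan-4-yl)-4-pentanoyl-2,3-dihydro-1-benzofuran-2-carboxylate, mixture of stereoisomers | CCCCCC(CC(C)=O)C1(C(=O)OC)Oc2cc(OC)cc(C(=O)CCCC)c2C1=O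
F3 | step 6 | methyl 2-[(2-hydroxy-4-oxo-6-pentylcyclohex-2-en-1-yl)oxy]-4-methoxy-6-pentanoylbenzoate, mixture of stereoisomers | CCCCCC1CC(=O)C=C(O)C1Oc1cc(OC)cc(C(=O)CCCC)c1C(=O)OC
F0 | step 7 | none | none
F0 | step 5 | none | none
A1 | direct plan | 2,4-bis(benzyloxy)-6-pentylbenzoic acid | CCCCCc1cc(OCc2ccccc2)cc(OCc2ccccc2)c1C(=O)O
A2 | direct plan | methyl 2-hydroxy-4-methoxy-6-pentanoylbenzoate | CCCCC(=O)c1cc(OC)cc(O)c1C(=O)OC
A3 | direct plan | methyl 2-[2,4-bis(benzyloxy)-6-pentylphenoxy]-4-methoxy-6-pentanoylbenzoate | CCCCCc1cc(OCc2ccccc2)cc(OCc2ccccc2)c1Oc1cc(OC)cc(C(=O)CCCC)c1C(=O)OC
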